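**Strategy.** Everything rests on cutting two bonds at neighbouring carbons of the benzene ring: C1'–C1 (ring to ketone carbon) and C2'–O (the ortho phenol). An aryne that inserts into the C(=O)–O bond of a carboxylic acid ends up with exactly this acyl/oxygen pair on adjacent ring carbons, so a single fluoride-triggered operation joins the complete (R)-2-silyloxy farnesylated acid to the ring and reveals the 2'-hydroxy ketone. The aryne precursor is an ortho-silylaryl triflate that carries the 4'-oxygen as an allyl ether and a bromine at C6', placed to steer the addition and reduced off afterwards; the acid takes its stereocentre from an oxazolidinone glycolate alkylation.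

Key step: step 7

Assumption: compounds 1, 7, 10 and 13 are purchased; the (2E,6E) geometry of 13 is carried unchanged into every later compound.

Step 1
Reactants: 1 4-(allyloxy)phenol
Product: 2 4-(allyloxy)-2,6-dibromophenol
Conditions: NBS (2.05 equiv), i-Pr2NH (10 mol%), CH2Cl2, 0 °C
Reagents that add atoms: N-bromosuccinimide, O=C1CCC(=O)N1Br
Why: Amine-catalysed electrophilic aromatic bromination with NBS goes to both positions ortho to the free phenol (para is blocked by the allyloxy group), and in anhydrous CH2Cl2 the strongly activated ring should react far faster than the terminal alkene of the allyl ether.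

Step 2
Reactants: 2 4-(allyloxy)-2,6-dibromophenol
Product: 6 4-(allyloxy)-2-bromo-6-(trimethylsilyl)phenyl trifluoromethanesulfonate, via silyl ether 3 (not isolated), via aryllithium 4 (not isolated), via lithium phenoxide 5 (not isolated)
Conditions: HMDS, THF, 70 °C, then volatiles removed; n-BuLi (1.0 equiv), THF, −100 → −78 °C; Tf2O, −100 °C → rt
Reagents that add atoms: hexamethyldisilazane, C[Si](C)(C)N[Si](C)(C)C; trifluoromethanesulfonic anhydride, O=S(=O)(OS(=O)(=O)C(F)(F)F)C(F)(F)F
Why: O-silylation, bromine–lithium exchange at one of the two equivalent C–Br bonds and an immediate 1,3 O→C silyl shift (retro-Brook rearrangement) give a phenoxide that deactivates the ring toward a second exchange and is triflated in the same flask, the standard one-pot entry to ortho-silylaryl triflates.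

Step 3
Reactants: 7 glycolic acid
Product: 9 2-(triisopropylsilyloxy)acetic acid, via bis-silyl derivative 8 (not isolated)
Conditions: TIPSCl (2.2 equiv), imidazole, DMF, rt; then K2CO3, MeOH/THF/H2O, rt; HCl to pH 3
Reagents that add atoms: chlorotriisopropylsilane, CC(C)[Si](Cl)(C(C)C)C(C)C
Why: Exhaustive silylation followed by mild carbonate solvolysis cleaves only the labile silyl ester and leaves the primary triisopropylsilyl ether (silyl protection with selective silyl ester cleavage).

Step 4
Reactants: 9 2-(triisopropylsilyloxy)acetic acid; 10 (S)-4-benzyloxazolidin-2-one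
Product: 12 (S)-4-benzyl-3-[2-(triisopropylsilyloxy)acetyl]oxazolidin-2-one, via mixed anhydride 11 (not isolated)
Conditions: t-BuCOCl, Et3N, THF, −20 °C; then 10, LiCl, −20 °C → rt
Reagents that add atoms: none
Why: Mixed pivalic anhydride activation and LiCl/Et3N-promoted N-acylation attach the acid to the auxiliary without strong base, the hindered pivaloyl carbonyl being spared.

Step 5
Reactants: 12 (S)-4-benzyl-3-[2-(triisopropylsilyloxy)acetyl]oxazolidin-2-one; 13 (2E,6E)-farnesyl bromide
Product: 15 (S)-4-benzyl-3-[(2R,4E,8E)-5,9,13-trimethyl-2-(triisopropylsilyloxy)tetradeca-4,8,12-trienoyl]oxazolidin-2-one, via sodium enolate 14 (not isolated)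
Conditions: NaN(SiMe3)2 (1.2 equiv), THF, −78 °C; then 13 (3 equiv), Bu4NI (cat.), −78 → −45 °C
Reagents that add atoms: none
Why: In this Evans-type asymmetric alkylation of an oxazolidinone glycolate, deprotonation gives the chelated Z-enolate 14 whose face syn to the C4 benzyl group is blocked, so the allylic bromide is attacked (SN2, alkene geometry untouched) from the opposite face, which for the (S)-auxiliary sets C2 as R.

Step 6
Reactants: 15 (S)-4-benzyl-3-[(2R,4E,8E)-5,9,13-trimethyl-2-(triisopropylsilyloxy)tetradeca-4,8,12-trienoyl]oxazolidin-2-one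
Product: 16 (R,4E,8E)-5,9,13-trimethyl-2-(triisopropylsilyloxy)tetradeca-4,8,12-trienoic acid
Conditions: LiOH, H2O2, THF/H2O, 0 °C; then Na2SO3; HCl to pH 3
Reagents that add atoms: hydrogen peroxide, OO
Why: The small, highly nucleophilic hydroperoxide anion attacks the exocyclic imide carbonyl selectively (LiOOH auxiliary cleavage) under cold basic conditions that should leave the C2 stereocentre, the silyl ether and the trisubstituted alkenes untouched, and sulfite reduces the peracid before acidification.

Step 7
Reactants: 6 4-(allyloxy)-2-bromo-6-(trimethylsilyl)phenyl trifluoromethanesulfonate; 16 (R,4E,8E)-5,9,13-trimethyl-2-(triisopropylsilyloxy)tetradeca-4,8,12-trienoic acid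
Product: 19 (R,4E,8E)-1-[4-(allyloxy)-2-bromo-6-hydroxyphenyl]-5,9,13-trimethyl-2-(triisopropylsilyloxy)tetradeca-4,8,12-trien-1-one, via cesium carboxylate 17 (not isolated), via aryne 18 (not isolated)
Conditions: CsF (4 equiv), 6 (1.3 equiv), THF, 125 °C, sealed tube
Reagents that add atoms: none
Why: Fluoride attacks the Me3Si group of 6 and triflate leaves to give aryne 18, while CsF turns 16 into carboxylate 17; the carboxylate oxygen adds to the aryne carbon remote from bromine (the future C2'), the aryl anion so formed at C1' attacks the adjacent ester carbonyl through a four-membered alkoxide, and C–O cleavage of that alkoxide gives the ortho-acyl phenoxide, protonated on work-up. The closest known reaction type is the fluoride-induced insertion of arynes into the C–O bond of carboxylic acids to form ortho-hydroxyaryl ketones, run hot in THF so that intramolecular acyl transfer outruns protonation to the aryl ester. No ring is closed, because the transient four-membered ring reopens at once. No stereocentre is created, and C2 should be carried through because a carboxylate is not enolised by fluoride, the product exists as a phenoxide whose donation into the ketone lowers the acidity of C2–H, and the bulky silyl ether shields that hydrogen. The step needs site selectivity between the two aryne carbons, and the bromine beside the triple bond secures it: its inductive pull and the distortion it imposes make the distal carbon the electrophilic and less hindered end and place the developing negative charge next to C–Br, which outweighs the weak opposite bias of the remote allyloxy group.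

Step 8
Reactants: 19 (R,4E,8E)-1-[4-(allyloxy)-2-bromo-6-hydroxyphenyl]-5,9,13-trimethyl-2-(triisopropylsilyloxy)tetradeca-4,8,12-trien-1-one
Product: 21 (R,4E,8E)-1-(2,4-dihydroxyphenyl)-5,9,13-trimethyl-2-(triisopropylsilyloxy)tetradeca-4,8,12-trien-1-one, via bromo diol 20 (not isolated)
Conditions: Pd(PPh3)4 (5 mol%), HCO2H/Et3N (excess), DMF, rt, then 80 °C
Reagents that add atoms: none
Why: Zerovalent palladium ionises the allyl aryl ether to a π-allyl complex that formate reduces to propene, and on warming it inserts into the C–Br bond activated by the ortho ketone, after which the arylpalladium formate loses CO2 and reductively eliminates Ar–H (Tsuji-type deallylation and palladium/formate hydrodehalogenation), the large excess of formate being there so that hydride capture outruns any reaction with the chain alkenes.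

Step 9
Reactants: 21 (R,4E,8E)-1-(2,4-dihydroxyphenyl)-5,9,13-trimethyl-2-(triisopropylsilyloxy)tetradeca-4,8,12-trien-1-one
Product: 22 (R,4E,8E)-1-(2,4-dihydroxyphenyl)-2-hydroxy-5,9,13-trimethyltetradeca-4,8,12-trien-1-one
Conditions: Bu4NF, AcOH (1:1), THF, 0 °C → rt
Reagents that add atoms: none
Why: Fluoride-mediated desilylation, buffered with acetic acid so that the alpha-hydroxy ketone and the phenols never meet a strongly basic medium, should free the C2 hydroxyl without touching the stereocentre or the triene.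

**Compound list**

1 | 4-(allyloxy)phenol | C=CCOc1ccc(O)cc1 | starting material
2 | 4-(allyloxy)-2,6-dibromophenol | C=CCOc1cc(Br)c(O)c(Br)c1 | intermediate
3 | [4-(allyloxy)-2,6-dibromophenoxy]trimethylsilane | C=CCOc1cc(Br)c(O[Si](C)(C)C)c(Br)c1 | intermediate (not isolated)
4 | [5-(allyloxy)-3-bromo-2-(trimethylsilyloxy)phenyl]lithium | [Li]c1cc(OCC=C)cc(Br)c1O[Si](C)(C)C | intermediate (not isolated)
5 | lithium 4-(allyloxy)-2-bromo-6-(trimethylsilyl)phenoxide | [Li+].[O-]c1c(Br)cc(OCC=C)cc1[Si](C)(C)C | intermediate (not isolated)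
6 | 4-(allyloxy)-2-bromo-6-(trimethylsilyl)phenyl trifluoromethanesulfonate | C[Si](C)(C)c1cc(OCC=C)cc(Br)c1OS(=O)(=O)C(F)(F)F | intermediate
7 | glycolic acid | OCC(=O)O | starting material
8 | triisopropylsilyl 2-(triisopropylsilyloxy)acetate | CC(C)[Si](OCC(=O)O[Si](C(C)C)(C(C)C)C(C)C)(C(C)C)C(C)C | intermediate (not isolated)
9 | 2-(triisopropylsilyloxy)acetic acid | CC(C)[Si](OCC(=O)O)(C(C)C)C(C)C | intermediate
10 | (S)-4-benzyloxazolidin-2-one | O=C1N[C@@H](Cc2ccccc2)CO1 | starting material
11 | pivalic 2-(triisopropylsilyloxy)acetic anhydride | CC(C)[Si](OCC(=O)OC(=O)C(C)(C)C)(C(C)C)C(C)C | intermediate (not isolated)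
12 | (S)-4-benzyl-3-[2-(triisopropylsilyloxy)acetyl]oxazolidin-2-one | CC(C)[Si](OCC(=O)N1[C@@H](Cc2ccccc2)COC1=O)(C(C)C)C(C)C | intermediate
13 | (2E,6E)-farnesyl bromide | CC(C)=CCC/C(C)=C/CC/C(C)=C/CBr | starting material
14 | sodium (Z)-1-[(S)-4-benzyl-2-oxooxazolidin-3-yl]-2-(triisopropylsilyloxy)ethen-1-olate | [Na+].[O-]/C(=C\O[Si](C(C)C)(C(C)C)C(C)C)N1[C@@H](Cc2ccccc2)COC1=O | intermediate (not isolated)
15 | (S)-4-benzyl-3-[(2R,4E,8E)-5,9,13-trimethyl-2-(triisopropylsilyloxy)tetradeca-4,8,12-trienoyl]oxazolidin-2-one | CC(C)=CCC/C(C)=C/CC/C(C)=C/C[C@@H](O[Si](C(C)C)(C(C)C)C(C)C)C(=O)N1[C@@H](Cc2ccccc2)COC1=O | intermediate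
16 | (R,4E,8E)-5,9,13-trimethyl-2-(triisopropylsilyloxy)tetradeca-4,8,12-trienoic acid | CC(C)=CCC/C(C)=C/CC/C(C)=C/C[C@@H](O[Si](C(C)C)(C(C)C)C(C)C)C(=O)O | intermediate
17 | cesium (R,4E,8E)-5,9,13-trimethyl-2-(triisopropylsilyloxy)tetradeca-4,8,12-trienoate | [Cs+].CC(C)=CCC/C(C)=C/CC/C(C)=C/C[C@@H](O[Si](C(C)C)(C(C)C)C(C)C)C(=O)[O-] | intermediate (not isolated)
18 | 5-(allyloxy)-3-bromobenzyne (5-(allyloxy)-3-bromo-1,2-didehydrobenzene) | C=CCOC1=CC#CC(Br)=C1 | intermediate (not isolated)
19 | (R,4E,8E)-1-[4-(allyloxy)-2-bromo-6-hydroxyphenyl]-5,9,13-trimethyl-2-(triisopropylsilyloxy)tetradeca-4,8,12-trien-1-one | CC(C)=CCC/C(C)=C/CC/C(C)=C/C[C@@H](O[Si](C(C)C)(C(C)C)C(C)C)C(=O)c1c(O)cc(OCC=C)cc1Br | intermediate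
20 | (R,4E,8E)-1-(2-bromo-4,6-dihydroxyphenyl)-5,9,13-trimethyl-2-(triisopropylsilyloxy)tetradeca-4,8,12-trien-1-one | CC(C)=CCC/C(C)=C/CC/C(C)=C/C[C@@H](O[Si](C(C)C)(C(C)C)C(C)C)C(=O)c1c(O)cc(O)cc1Br | intermediate (not isolated)
21 | (R,4E,8E)-1-(2,4-dihydroxyphenyl)-5,9,13-trimethyl-2-(triisopropylsilyloxy)tetradeca-4,8,12-trien-1-one | CC(C)=CCC/C(C)=C/CC/C(C)=C/C[C@@H](O[Si](C(C)C)(C(C)C)C(C)C)C(=O)c1ccc(O)cc1O | intermediate
22 | (R,4E,8E)-1-(2,4-dihydroxyphenyl)-2-hydroxy-5,9,13-trimethyltetradeca-4,8,12-trien-1-one | CC(C)=CCC/C(C)=C/CC/C(C)=C/C[C@@H](O)C(=O)c1ccc(O)cc1O | target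

**Total step count:** 9.
**Longest linear sequence:** 7 steps (steps 3 to 9, from glycolic acid 7); the aryne-precursor branch (steps 1 and 2) joins at step 7.

**Steps most likely to fail**

Step 7 (aryne insertion). Four processes may defeat it:
- the C1' aryl anion may be protonated before acyl transfer, which stops at O-arylation;
- the aryne may be consumed in ene reactions with the trisubstituted alkenes of the chain;
- hot fluoride may cleave the silyl ether or erode the C2 configuration;
- site control between the two aryne carbons may be incomplete.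

The fallback replaces the aryne by acylation of a preformed aryl anion, without bromine on the ring; it sets out from 16 and returns to the route at 21. Acid 16 is condensed with MeNHOMe·HCl (EDC, HOBt, i-Pr2NEt, CH2Cl2) to the Weinreb amide (R,4E,8E)-N-methoxy-N,5,9,13-tetramethyl-2-(triisopropylsilyloxy)tetradeca-4,8,12-trienamide F1. Purchased 4-bromoresorcinol is allylated twice (allyl bromide, K2CO3, acetone, reflux) to 2,4-bis(allyloxy)-1-bromobenzene F2. Bromine–lithium exchange of F2 (n-BuLi, THF, −78 °C) and addition of the aryllithium to F1 should give, through the chelated tetrahedral adduct that collapses only on work-up, (R,4E,8E)-1-[2,4-bis(allyloxy)phenyl]-5,9,13-trimethyl-2-(triisopropylsilyloxy)tetradeca-4,8,12-trien-1-one F3. Pd(PPh3)4 with morpholine in THF at rt then removes both allyl groups to give 21, which goes on to step 9.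

Step 5 (glycolate alkylation). The silyloxy enolate may decompose (loss of the auxiliary, silyl migration) faster than it is alkylated by the allylic bromide, and facial control may be incomplete with the bulky, weakly chelating silyl ether. The fallback forms the C2–O bond on a finished carbon chain instead of the C2–C3 bond; it sets out from 13 and returns at 16. The dianion of acetic acid (LiN(i-Pr)2, 2 equiv, THF/DMPU) is alkylated with 13 to (4E,8E)-5,9,13-trimethyltetradeca-4,8,12-trienoic acid F4. This is attached to purchased (R)-4-benzyloxazolidin-2-one (t-BuCOCl, Et3N, LiCl, THF) to give (R)-4-benzyl-3-[(4E,8E)-5,9,13-trimethyltetradeca-4,8,12-trienoyl]oxazolidin-2-one F5. Its sodium Z-enolate (NaN(SiMe3)2, THF, −78 °C) is hydroxylated with 2-(phenylsulfonyl)-3-phenyloxaziridine on the face away from the benzyl group, which for the (R)-auxiliary should give (R)-4-benzyl-3-[(2R,4E,8E)-2-hydroxy-5,9,13-trimethyltetradeca-4,8,12-trienoyl]oxazolidin-2-one F6. Silylation (TIPSOTf, 2,6-lutidine, CH2Cl2) gives (R)-4-benzyl-3-[(2R,4E,8E)-5,9,13-trimethyl-2-(triisopropylsilyloxy)tetradeca-4,8,12-trienoyl]oxazolidin-2-one F7, and LiOH/H2O2 cleavage as in step 6 releases 16.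

Step 8 (deallylation and C–Br reduction). Reduction of the C–Br bond may stall, palladium hydride may shift double bonds along the chain, and the arylpalladium intermediate may add to the C4=C5 alkene (Heck-type cyclisation) before formate reaches it. The fallback spends the halogen in the bond-forming event, so no C–Br bond has to be reduced next to the triene; it sets out from 16 and returns at the target 22. Purchased 4-bromoresorcinol is silylated at its less hindered hydroxyl (TIPSCl, 1.0 equiv, imidazole, CH2Cl2, 0 °C) to 2-bromo-5-(triisopropylsilyloxy)phenol F8. Steglich esterification with 16 (DCC, DMAP, CH2Cl2) gives 2-bromo-5-(triisopropylsilyloxy)phenyl (R,4E,8E)-5,9,13-trimethyl-2-(triisopropylsilyloxy)tetradeca-4,8,12-trienoate F9. Bromine–lithium exchange (t-BuLi, 2 equiv, THF, −100 °C) triggers the 1,3 O→C acyl shift (anionic Fries-type rearrangement) to (R,4E,8E)-1-[2-hydroxy-4-(triisopropylsilyloxy)phenyl]-5,9,13-trimethyl-2-(triisopropylsilyloxy)tetradeca-4,8,12-trien-1-one F10. Bu4NF/AcOH in THF then removes both silyl groups to give 22.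

**Further compounds**

F1 | step 7 | (R,4E,8E)-N-methoxy-N,5,9,13-tetramethyl-2-(triisopropylsilyloxy)tetradeca-4,8,12-trienamide | CC(C)=CCC/C(C)=C/CC/C(C)=C/C[C@@H](O[Si](C(C)C)(C(C)C)C(C)C)C(=O)N(C)OC
F2 | step 7 | 2,4-bis(allyloxy)-1-bromobenzene | C=CCOc1ccc(Br)c(OCC=C)c1
F3 | step 7 | (R,4E,8E)-1-[2,4-bis(allyloxy)phenyl]-5,9,13-trimethyl-2-(triisopropylsilyloxy)tetradeca-4,8,12-trien-1-one | CC(C)=CCC/C(C)=C/CC/C(C)=C/C[C@@H](O[Si](C(C)C)(C(C)C)C(C)C)C(=O)c1ccc(OCC=C)cc1OCC=C
F4 | step 5 | (4E,8E)-5,9,13-trimethyltetradeca-4,8,12-trienoic acid | CC(C)=CCC/C(C)=C/CC/C(C)=C/CCC(=O)O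
F5 | step 5 | (R)-4-benzyl-3-[(4E,8E)-5,9,13-trimethyltetradeca-4,8,12-trienoyl]oxazolidin-2-one | CC(C)=CCC/C(C)=C/CC/C(C)=C/CCC(=O)N1[C@H](Cc2ccccc2)COC1=O
F6 | step 5 | (R)-4-benzyl-3-[(2R,4E,8E)-2-hydroxy-5,9,13-trimethyltetradeca-4,8,12-trienoyl]oxazolidin-2-one | CC(C)=CCC/C(C)=C/CC/C(C)=C/C[C@@H](O)C(=O)N1[C@H](Cc2ccccc2)COC1=O
F7 | step 5 | (R)-4-benzyl-3-[(2R,4E,8E)-5,9,13-trimethyl-2-(triisopropylsilyloxy)tetradeca-4,8,12-trienoyl]oxazolidin-2-one | CC(C)=CCC/C(C)=C/CC/C(C)=C/C[C@@H](O[Si](C(C)C)(C(C)C)C(C)C)C(=O)N1[C@H](Cc2ccccc2)COC1=O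
F8 | step 8 | 2-bromo-5-(triisopropylsilyloxy)phenol | Oc1cc(O[Si](C(C)C)(C(C)C)C(C)C)ccc1Br
F9 | step 8 | 2-bromo-5-(triisopropylsilyloxy)phenyl (R,4E,8E)-5,9,13-trimethyl-2-(triisopropylsilyloxy)tetradeca-4,8,12-trienoate | CC(C)=CCC/C(C)=C/CC/C(C)=C/C[C@@H](O[Si](C(C)C)(C(C)C)C(C)C)C(=O)Oc1cc(O[Si](C(C)C)(C(C)C)C(C)C)ccc1Br
F10 | step 8 | (R,4E,8E)-1-[2-hydroxy-4-(triisopropylsilyloxy)phenyl]-5,9,13-trimethyl-2-(triisopropylsilyloxy)tetradeca-4,8,12-trien-1-one | CC(C)=CCC/C(C)=C/CC/C(C)=C/C[C@@H](O[Si](C(C)C)(C(C)C)C(C)C)C(=O)c1ccc(O[Si](C(C)C)(C(C)C)C(C)C)cc1O
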